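Start from the target: its share in target plus side product, the selectivity, is asked for the flasks below, and the way to reach it is to count how many lifetimes of each step fit into the hour.

| flask | starting material | temperature | remark | time |
|---|---|---|---|---|
| oak | 0.065 M | −6 °C | run made earlier |  |
| elm | 0.098 M | 35 °C | run made earlier |  |
| delta | 0.13 M | 0 °C |  | 1.0 h |
| alpha | 0.13 M | 25 °C |  | 1.0 h |
| beta | 0.13 M | 50 °C |  | 1.0 h |
| gamma | 0.13 M | −25 °C |  | 1.0 h |

| run | time / min | target / % | side product / % |
|---|---|---|---|
| oak | 2.50 | 0 | 3 |
| oak | 8.00 | 5 | 0 |
| oak | 12.0 | 8 | 1 |
| oak | 20.0 | 10 | 3 |
| oak | 30.0 | 15 | 2 |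
| oak | 40.0 | 21 | 1 |
| elm | 0.500 | 21 | 3 |
| elm | 0.833 | 33 | 0 |
| elm | 1.33 | 45 | 0 |
| elm | 2.00 | 53 | 2 |
| elm | 4.00 | 60 | 6 |
| elm | 8.00 | 60 | 8 |

(readings scatter by 1.5 percentage points)

- the flask with the highest share of target in all that became target or side product ("all alike" if they lie within 1.5 percentage points) (delta / alpha / beta / gamma / all alike)
- share of target in all that became target or side product, delta
- share of target in all that became target or side product, alpha
- share of target in all that became target or side product, beta
- share of target in all that became target or side product, gamma



Take the lifetime of the starting material as the time of a reading divided by the natural logarithm of charged over left, assuming first order and counting target as what has gone. Oak reads 21 % at 40.0 min and elm reads 21 % at 0.500 min, so the lifetimes are 170 min and 2.12 min. These give an activation energy of 73.2 kJ/mol, and for gamma a lifetime of 2110 min.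

Now reforge the weak link, the single oak reading with its scatter of 1.5 percentage points. Oak's reading at 30.0 min gives 185 min, so the energy becomes 74.6 kJ/mol and the gamma lifetime 2410 min, the lifetime of the starting material to carry forward. Gamma's hour is then a count of 0.0249 lifetimes, so expect [target] at 2.46 % of the charge. The same energy gives counts of 0.679 for delta, 10.7 for alpha and 109 for beta. Commit to no share for alpha or beta, since elm's target reads 60 % and 60 % on its last two readings, less than the 97.7 % that the simple count expects by the last one.

For the side step, elm's side product climbs from 2 % to 8 % over its last readings, a lifetime of about 60.0 min for target. Borrow the same energy, as a guess, and gamma's becomes 68200 min. Target there averages half its final level over the hour, so expect side product at about 0.0440 % of target. Name gamma as the flask with the highest share, at about >99.9 %, since its count is the lowest.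

The forecast named gamma and gave 96 %, 78 %, 12 % and 98 % for delta, alpha, beta and gamma, saying of beta “side product dominates after an hour”, and its gamma share is lower than mine.

The simulation names gamma, with 96.5 %, 58.8 %, 64.0 % and >99.9 % in that order.

    target + released group → side product (k = 0.00360 /M/s, Ea = 59.0 kJ/mol)
    starting material ⇌ target + released group (K = 0.0910 M, k = 0.00320 /s, Ea = 75.0 kJ/mol, ΔH = 10.0 kJ/mol)
    released group → by-product carried off (k = 1.20 × 10⁻⁴ /s, Ea = 105 kJ/mol)
    (constants at 25 °C)

At 1.00 h gamma holds 2.56 % target and 0 % side product, against the 2.46 % counted from 2410 min. Use that lifetime once more on gamma read at 4.0 h: the count is 0.0995, so expect 9.47 % target. That reading holds 9.73 %.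

The data are simulated from invented constants; the scatter is artificial.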